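(The earlier runs and the new flask were generated by integration on assumed constants; scatter was added.)

The ratio of target to dissolved starting material at the plateau is the number to watch. Blue, whose last 3 readings average 17.0% target, gives 0.205. Green gives 0.215, and ochre, with 27.9% of its solid substrate undissolved, gives 0.190. Teal, with twice the reagent, gives 0.452.

| setting | blue | green | ochre | teal | epsilon | theta | beta |
|---|---|---|---|---|---|---|---|
| solid substrate | 10 mM | 6.7 mM | 15 mM | 10 mM | 10 mM | 10 mM | 10 mM |
| reagent | 10 mM | 10 mM | 10 mM | 20 mM | 10.0 mM (fed, over 8.0 min) | 10.0 mM | 10.0 mM |
| second substrate | 2 mM | 2 mM | 2 mM | 2 mM | 2.00 mM | 2.00 mM (fed, over 8.0 min) | 2.00 mM |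
| remark | run made earlier | run made earlier | run made earlier | run made earlier | all else is in the flask from the start; the feed brings no volume worth counting | all else is in the flask from the start; the feed brings no volume worth counting | everything together at the start |
| time |  |  |  |  | 10 min | 10 min | 10 min |

- blue (time / min: target / %, solid substrate / %): 2.00: 10.8, 14.0; 4.00: 16.1, 0; 6.00: 17.1, 0.3; 8.00: 17.6, 0; 10.0: 16.4, 0.9
- green (time / min: target / %, solid substrate / %): 1.50: 11.2, 0; 3.00: 16.3, 0; 5.00: 17.6, 0.1; 6.00: 17.7, 0.2; 8.00: 17.0, 0
- ochre (time / min: target / %, solid substrate / %): 0.667: 1.6, 68.8; 1.33: 4.6, 53.2; 2.50: 8.9, 37.7; 4.00: 10.8, 31.4; 8.00: 11.5, 27.9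
- teal (time / min: target / %, solid substrate / %): 0.667: 4.9, 52.8; 1.33: 13.2, 25.1; 2.50: 25.3, 0.1; 4.00: 29.4, 0.8; 8.00: 30.9, 0.7

(standard deviation of a reading: 0.5 percentage points)

- solid, in amounts per volume of the solution: solid substrate
- the earlier runs were read with a standard deviation of 0.5 percentage points
- steps thought possible: starting material + reagent <-> target; second substrate + reagent <-> second product; second substrate -> decomposition product; solid substrate <-> starting material
- at the start none of the solid substrate is in solution

- which flask leads in amount of target, in percent of the solid substrate charged ("all alike" within 1.5 percentage points) (epsilon / theta / beta / all alike)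
- how much target is there at the end, in percent of the solid substrate charged: epsilon
- how much target is there at the end, in percent of the solid substrate charged: theta
- how much target is there at the end, in percent of the solid substrate charged: beta

So in these runs the ratio moved with reagent and stayed near blue's value when the solid changed, which we read as thermodynamic control over the step from starting material and reagent to target. The balance of reagent then matters: free reagent is the charge less what target and second product hold. Asking that blue and teal share one ratio per unit of free reagent gives about 1.12 mM of second product, which leaves blue 7.18 mM free. Dividing gives a reading of 28.6 L mol⁻¹, the hold constant: the plateau ratio of target to dissolved starting material per unit of free reagent.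

Now the ladder of times. On the first rung, blue's gap to its plateau closes with a time of about 1.05 min, as read from its first readings. On the next, blue's solid substrate reads 14.0% after 2.00 min and 0% after 4.00 min, so blue is by then a solution within the scatter of its readings. Above these lies the feed of 8.0 min in epsilon and theta, longer than the settling, so we expect target in epsilon to follow its reagent with a lag. After the feed come 2.00 min, twice the settling time. All three flasks end with the same charges, so we reckon 17.0% for each.

The forecast gives 18.3% for epsilon, 17.2% for theta and 17% for beta, verdict all alike, and says: “The plateau in target is an equilibrium, not reagent exhaustion.” We part on epsilon, where it stands 1.3 percentage points above our figure.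

The flasks give 16.7% for epsilon, 17.1% for theta and 16.8% for beta, so the verdict is all alike.

    starting material + reagent ⇌ target (K = 29.0 L mol⁻¹, k = 0.350 L mol⁻¹ s⁻¹)
    second substrate + reagent ⇌ second product (K = 290 L mol⁻¹, k = 0.930 L mol⁻¹ s⁻¹)
    second substrate → decomposition product (k = 1.70 × 10⁻⁵ s⁻¹)
    solid substrate ⇌ starting material, rate k4*(cs4 - [starting material]) while solid is left; crystals form when [starting material] > cs4 (solubility = 9.00 mM, k = 0.0180 s⁻¹)

The return of target to starting material and reagent holds theta down: the same flask without that return ends at 62.8% against 17.1%. Theta keeps 70% of its reagent, 7.03 mM free, so the hold constant predicts a ratio of 0.201, and theta stands at 0.206. Moving the reagent charge takes a flask away from the forecast's 17.2% for theta: theta's neighbour with 4.0 mM of reagent keeps 64.5% of it, the hold constant predicts 0.0738, and that flask ends with 6.92% target over 90.1% starting material, a ratio of 0.0768.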